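**Strategy.** Everything rests on cutting both bonds of the C3 ketone, which lies in the ten-membered ring (C1–C10) between the alkenyl carbons C2 (E C1=C2) and C4 (Z C4=C5), so that C3 is supplied by carbon monoxide. A carbonylative Stille macrocyclization forms C3–C4 and C2–C3 and closes the carbocycle in one operation, with all five stereocentres and both alkene geometries already set. Its precursor is the seco trans α-methylene γ-lactone (O6–C12) carrying the C4 Z-alkenyl iodide, the C2 E-alkenylstannane, the C8 (R)-2-methylbutanoate, a free C10 hydroxyl and a C15 silyl ether, assembled by a zinc Barbier union and an invertive esterification.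

Key step: step 14

Remark: germacrane numbering is used for all intermediates (ring C1–C10; C11, C12, C13 lactone carbons; C14 on C10; C15 on C4); compounds 1, 2, 8, 11 and 21 are taken as commercial.

Assumption: the zinc Barbier addition of step 12 follows the closed chair transition state usual for 3-(bromomethyl)butenolides, so the C8 carbinol forms as the 8S epimer and is inverted in step 13.

**Fragment 1: bromomethylbutenolide 10 (C4–C7, C11–C13, C15)**

Step 1
Reactants: 1 tert-butyldimethyl(prop-2-yn-1-yloxy)silane; 2 acrolein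
Product: 4 rac-6-(tert-butyldimethylsilyloxy)hex-1-en-4-yn-3-ol, via lithium acetylide 3 (not isolated)
Conditions: n-BuLi, THF, −78 °C; then 2, −78 °C; aq NH4Cl
Reagents that add atoms: none
Why: 1,2-addition of a lithium acetylide to an enal, the hard alkynyllithium attacking the carbonyl of acrolein at low temperature; the carbinol (C6) is racemic and is resolved in step 3.

Step 2
Reactants: 4 rac-6-(tert-butyldimethylsilyloxy)hex-1-en-4-yn-3-ol
Product: 6 rac-(Z)-6-(tert-butyldimethylsilyloxy)-5-iodohexa-1,4-dien-3-ol, via alkenylalanate 5 (not isolated)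
Conditions: NaAlH2(OCH2CH2OMe)2 (Red-Al), THF, 0 °C; then EtOAc, I2, −78 °C
Reagents that add atoms: iodine, II
Why: alkoxide-directed trans-hydroalumination of a propargylic alcohol followed by iodinolysis with retention puts H on C5 and iodine on C4 cis to C6, which is the Z alkenyl iodide.

Step 3
Reactants: 6 rac-(Z)-6-(tert-butyldimethylsilyloxy)-5-iodohexa-1,4-dien-3-ol
Product: 7 (S,Z)-6-(tert-butyldimethylsilyloxy)-5-iodohexa-1,4-dien-3-ol
Conditions: Ti(OiPr)4, L-(+)-DIPT, t-BuOOH (0.6 equiv), 4 Å MS, CH2Cl2, −20 °C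
Reagents that add atoms: none
Why: Sharpless kinetic resolution, in which L-(+)-DIPT should epoxidise the vinyl group of the (R)-alcohol and leave the (S)-alcohol, whose only matched alkene is the deactivated Z iodoalkene; this fixes C6.

Step 4
Reactants: 7 (S,Z)-6-(tert-butyldimethylsilyloxy)-5-iodohexa-1,4-dien-3-ol; 8 2-(bromomethyl)acrylic acid
Product: 9 (S,Z)-6-(tert-butyldimethylsilyloxy)-5-iodohexa-1,4-dien-3-yl 2-(bromomethyl)acrylate
Conditions: DCC, DMAP (cat.), CH2Cl2, −20 to 0 °C
Reagents that add atoms: none
Why: Steglich esterification of a secondary allylic alcohol, with catalytic DMAP at low temperature to limit attack on the allylic bromide; C6 is not involved.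

Step 5
Reactants: 9 (S,Z)-6-(tert-butyldimethylsilyloxy)-5-iodohexa-1,4-dien-3-yl 2-(bromomethyl)acrylate
Product: 10 (S)-3-(bromomethyl)-5-[(Z)-3-(tert-butyldimethylsilyloxy)-2-iodoprop-1-en-1-yl]furan-2(5H)-one
Conditions: second-generation Grubbs catalyst (5 mol%), CH2Cl2, 40 °C, dilute
Reagents that add atoms: none
Why: ring-closing metathesis between the terminal vinyl group and the acrylate methylene closes the butenolide (C7=C11) with loss of ethene, the trisubstituted iodoalkene being inert.

**Fragment 2: stannyl aldehyde 18 (C8–C10, C1, C2, C14)**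

Step 6
Reactants: 11 (R)-citramalic acid
Product: 12 (R)-2-(2,2,4-trimethyl-5-oxo-1,3-dioxolan-4-yl)acetic acid
Conditions: 2,2-dimethoxypropane, PPTS (cat.), rt
Reagents that add atoms: 2,2-dimethoxypropane, COC(C)(C)OC
Why: acid-catalysed dioxolanone (acetonide) formation engages the α-hydroxy acid and leaves the CH2CO2H arm free; the quaternary stereocentre (C10) is not touched.

Step 7
Reactants: 12 (R)-2-(2,2,4-trimethyl-5-oxo-1,3-dioxolan-4-yl)acetic acid
Product: 14 (R)-3-hydroxy-3-methyldihydrofuran-2(3H)-one, via hydroxyethyl dioxolanone 13 (not isolated)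
Conditions: BH3·SMe2, THF, 0 °C to rt; MeOH; then TsOH (cat.), CH2Cl2, rt
Reagents that add atoms: none
Why: borane reduces the free carboxylic acid chemoselectively beside the dioxolanone, and acid-catalysed transesterification then gives the γ-lactone with release of acetone.

Step 8
Reactants: 14 (R)-3-hydroxy-3-methyldihydrofuran-2(3H)-one
Product: 15 (3R)-3-methyltetrahydrofuran-2,3-diol (lactol, both anomers)
Conditions: iBu2AlH (DIBAL-H, 2.2 equiv), CH2Cl2, −78 °C
Reagents that add atoms: none
Why: partial reduction of a lactone to the lactol, the tetrahedral aluminate being stable at low temperature.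

Step 9
Reactants: 15 (3R)-3-methyltetrahydrofuran-2,3-diol
Product: 16 (R)-3-methylpent-4-yne-1,3-diol
Conditions: dimethyl (1-diazo-2-oxopropyl)phosphonate, K2CO3, MeOH, 0 °C to rt
Reagents that add atoms: dimethyl (1-diazo-2-oxopropyl)phosphonate (Ohira–Bestmann reagent), COP(=O)(OC)C(=[N+]=[N-])C(C)=O
Why: Seyferth–Gilbert homologation with the Ohira–Bestmann reagent acts on the open hydroxy aldehyde form of the lactol; the α-carbon is quaternary, so it cannot epimerise.

Step 10
Reactants: 16 (R)-3-methylpent-4-yne-1,3-diol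
Product: 17 (R,E)-3-methyl-5-(tributylstannyl)pent-4-ene-1,3-diol
Conditions: Bu3SnH, PdCl2(PPh3)2 (2 mol%), THF, 0 °C
Reagents that add atoms: tributyltin hydride, CCCC[SnH](CCCC)CCCC
Why: palladium-catalysed syn hydrostannation of a terminal alkyne, the fully substituted propargylic carbon steering tin to the terminus to give the E alkenylstannane (C1=C2).

Step 11
Reactants: 17 (R,E)-3-methyl-5-(tributylstannyl)pent-4-ene-1,3-diol
Product: 18 (R,E)-3-hydroxy-3-methyl-5-(tributylstannyl)pent-4-enal
Conditions: Dess–Martin periodinane, NaHCO3, CH2Cl2, 0 °C; used at once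
Reagents that add atoms: none
Why: Dess–Martin oxidation takes only the primary alcohol because the tertiary one cannot be oxidised, and the buffered medium spares the alkenylstannane.

**Union and endgame**

Step 12
Reactants: 10 (S)-3-(bromomethyl)-5-[(Z)-3-(tert-butyldimethylsilyloxy)-2-iodoprop-1-en-1-yl]furan-2(5H)-one; 18 (R,E)-3-hydroxy-3-methyl-5-(tributylstannyl)pent-4-enal
Product: 20 (4R,5S)-5-[(Z)-3-(tert-butyldimethylsilyloxy)-2-iodoprop-1-en-1-yl]-4-[(1S,3R,E)-1,3-dihydroxy-3-methyl-5-(tributylstannyl)pent-4-en-1-yl]-3-methylenedihydrofuran-2(3H)-one, via allylzinc bromide 19 (not isolated)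
Conditions: Zn dust, THF/sat. aq NH4Cl, 0 °C to rt
Reagents that add atoms: none
Why: zinc Barbier allylation in which the 2-(alkoxycarbonyl)allylzinc reacts at its γ-carbon C7: the aldehyde adds anti to the C6 substituent (trans lactone, C7 set) through a Zimmerman–Traxler chair in which ring carbon C6 is locked trans to CH2Zn, giving the anti (8S) carbinol, while the alkenyl iodide and stannane are inert to zinc.

Step 13
Reactants: 20 the lactone diol of step 12; 21 (R)-2-methylbutanoic acid
Product: 22 (1R,3R,E)-1-[(2S,3R)-2-[(Z)-3-(tert-butyldimethylsilyloxy)-2-iodoprop-1-en-1-yl]-4-methylene-5-oxotetrahydrofuran-3-yl]-3-hydroxy-3-methyl-5-(tributylstannyl)pent-4-en-1-yl (R)-2-methylbutanoate (seco lactone; germacrane 6S,7R,8R,10R)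
Conditions: PPh3, DIAD, toluene, 0 °C to rt
Reagents that add atoms: none
Why: Mitsunobu esterification, in which the secondary C8 alcohol is activated as the alkoxyphosphonium and displaced by the carboxylate with inversion (8S to 8R), the tertiary C10 alcohol being too hindered to react.

Step 14
Reactants: 22 the seco lactone of step 13
Product: 23 15-O-tert-butyldimethylsilyl ether of the target, (6R,7R,8R,10R)-15-(tert-butyldimethylsilyloxy)-10-hydroxy-8-[(R)-2-methylbutanoyloxy]-3-oxogermacra-1(E),4(Z),11(13)-trien-12,6-olide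
Conditions: Pd2(dba)3 (10 mol%), AsPh3 (40 mol%), CO (3 atm), NMP, 50 °C, slow addition to 0.002 M, dark
Reagents that add atoms: carbon monoxide, [C-]#[O+]
Why: Zerovalent palladium (AsPh3-ligated) inserts into the C4–I bond with retention, CO insertion gives the divalent acylpalladium at C3, the C2 alkenylstannane transmetalates intramolecularly with retention, and reductive elimination forms C2–C3. The closest known reaction type is the carbonylative Stille coupling of an alkenyl iodide with an alkenylstannane, which has been used intramolecularly to close macrocyclic cross-conjugated dienones. The ten-membered carbocycle closes end to end in the C2–C3 reductive elimination from an eleven-membered acyl(alkenyl)palladacycle, both new bonds ending at the new sp2 carbon C3 inside the ring. No stereocentre is formed, and the Z (C4=C5) and E (C1=C2) geometries are carried through because every elementary step is stereoretentive. The step needs carbonylation to outrun direct C2–C4 coupling, and cyclization to outrun oligomerization and acylpalladation of the C11=C13 methylene: CO pressure and the strain of the alternative nine-membered diene should secure the first; high dilution and the turn imposed by the Z alkene and the trans lactone, which hold C2 and C4 close, should secure the second, while the neutral medium spares the ester, the free C10 hydroxyl and the α-methylene lactone.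

Step 15
Reactants: 23 the macrocyclic silyl ether of step 14
Product: 24 target, (6R,7R,8R,10R)-10,15-dihydroxy-8-[(R)-2-methylbutanoyloxy]-3-oxogermacra-1(E),4(Z),11(13)-trien-12,6-olide
Conditions: HF·pyridine, pyridine, THF, 0 °C, dark
Reagents that add atoms: none
Why: fluoride cleavage of a primary allylic silyl ether with pyridine-buffered HF, a near-neutral medium that should avoid acyl migration and oxa-Michael addition; light is excluded to prevent E/Z isomerisation of the dienone.

**Compound list**

1 | tert-butyldimethyl(prop-2-yn-1-yloxy)silane | C#CCO[Si](C)(C)C(C)(C)C | starting material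
2 | acrolein | C=CC=O | starting material
3 | lithium 3-(tert-butyldimethylsilyloxy)prop-1-yn-1-ide (lithium acetylide) | [Li]C#CCO[Si](C)(C)C(C)(C)C | intermediate (not isolated)
4 | rac-6-(tert-butyldimethylsilyloxy)hex-1-en-4-yn-3-ol | C=CC(O)C#CCO[Si](C)(C)C(C)(C)C | intermediate
5 | sodium alkenylalanate (cyclic alkoxy(alkenyl)bis(2-methoxyethoxy)aluminate from 4) | C=CC1O[Al-](OCCOC)(OCCOC)C(CO[Si](C)(C)C(C)(C)C)=C1.[Na+] | intermediate (not isolated)
6 | rac-(Z)-6-(tert-butyldimethylsilyloxy)-5-iodohexa-1,4-dien-3-ol | C=CC(O)/C=C(/CO[Si](C)(C)C(C)(C)C)I | intermediate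
7 | (S,Z)-6-(tert-butyldimethylsilyloxy)-5-iodohexa-1,4-dien-3-ol | C=C[C@H](O)/C=C(/CO[Si](C)(C)C(C)(C)C)I | intermediate
8 | 2-(bromomethyl)acrylic acid | C=C(CBr)C(=O)O | starting material
9 | (S,Z)-6-(tert-butyldimethylsilyloxy)-5-iodohexa-1,4-dien-3-yl 2-(bromomethyl)acrylate | C=C(CBr)C(=O)O[C@@H](C=C)/C=C(/CO[Si](C)(C)C(C)(C)C)I | intermediate
10 | (S)-3-(bromomethyl)-5-[(Z)-3-(tert-butyldimethylsilyloxy)-2-iodoprop-1-en-1-yl]furan-2(5H)-one | O=C1O[C@H](/C=C(/CO[Si](C)(C)C(C)(C)C)I)C=C1CBr | intermediate
11 | (R)-citramalic acid | C[C@@](O)(CC(=O)O)C(=O)O | starting material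
12 | (R)-2-(2,2,4-trimethyl-5-oxo-1,3-dioxolan-4-yl)acetic acid | C[C@]1(CC(=O)O)OC(C)(C)OC1=O | intermediate
13 | (R)-5-(2-hydroxyethyl)-2,2,5-trimethyl-1,3-dioxolan-4-one | C[C@]1(CCO)OC(C)(C)OC1=O | intermediate (not isolated)
14 | (R)-3-hydroxy-3-methyldihydrofuran-2(3H)-one | C[C@@]1(O)CCOC1=O | intermediate
15 | (3R)-3-methyltetrahydrofuran-2,3-diol (lactol, both anomers) | C[C@@]1(O)CCOC1O | intermediate
16 | (R)-3-methylpent-4-yne-1,3-diol | C#C[C@](C)(O)CCO | intermediate
17 | (R,E)-3-methyl-5-(tributylstannyl)pent-4-ene-1,3-diol | CCCC[Sn](CCCC)(CCCC)/C=C/[C@](C)(O)CCO | intermediate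
18 | (R,E)-3-hydroxy-3-methyl-5-(tributylstannyl)pent-4-enal | CCCC[Sn](CCCC)(CCCC)/C=C/[C@](C)(O)CC=O | intermediate
19 | allylzinc bromide from 10, {(S)-5-[(Z)-3-(tert-butyldimethylsilyloxy)-2-iodoprop-1-en-1-yl]-2-oxo-2,5-dihydrofuran-3-yl}methylzinc bromide | O=C1O[C@H](/C=C(/CO[Si](C)(C)C(C)(C)C)I)C=C1C[Zn]Br | intermediate (not isolated)
20 | (4R,5S)-5-[(Z)-3-(tert-butyldimethylsilyloxy)-2-iodoprop-1-en-1-yl]-4-[(1S,3R,E)-1,3-dihydroxy-3-methyl-5-(tributylstannyl)pent-4-en-1-yl]-3-methylenedihydrofuran-2(3H)-one | C=C1C(=O)O[C@H](/C=C(/CO[Si](C)(C)C(C)(C)C)I)[C@H]1[C@@H](O)C[C@@](C)(O)/C=C/[Sn](CCCC)(CCCC)CCCC | intermediate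
21 | (R)-2-methylbutanoic acid | CC[C@@H](C)C(=O)O | starting material
22 | seco lactone, (1R,3R,E)-1-[(2S,3R)-2-[(Z)-3-(tert-butyldimethylsilyloxy)-2-iodoprop-1-en-1-yl]-4-methylene-5-oxotetrahydrofuran-3-yl]-3-hydroxy-3-methyl-5-(tributylstannyl)pent-4-en-1-yl (R)-2-methylbutanoate | C=C1C(=O)O[C@H](/C=C(/CO[Si](C)(C)C(C)(C)C)I)[C@H]1[C@H](OC(=O)[C@H](C)CC)C[C@@](C)(O)/C=C/[Sn](CCCC)(CCCC)CCCC | intermediate (precursor of the key step)
23 | 15-O-tert-butyldimethylsilyl ether of the target (6R,7R,8R,10R; E C1=C2, Z C4=C5) | C=C1C(=O)O[C@@H]2/C=C(/CO[Si](C)(C)C(C)(C)C)C(=O)/C=C/[C@](C)(O)C[C@@H](OC(=O)[C@H](C)CC)[C@@H]12 | intermediate (product of the key step)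
24 | target, (6R,7R,8R,10R)-10,15-dihydroxy-8-[(R)-2-methylbutanoyloxy]-3-oxogermacra-1(E),4(Z),11(13)-trien-12,6-olide | C=C1C(=O)O[C@@H]2/C=C(/CO)C(=O)/C=C/[C@](C)(O)C[C@@H](OC(=O)[C@H](C)CC)[C@@H]12 | target

**Step count.** 15 steps in total. The longest linear sequence is 10 steps, from (R)-citramalic acid 11 through steps 6 to 15; the butenolide branch from 1 is 9 steps (steps 1 to 5, then 12 to 15).

**Steps most likely to fail**

1. Step 14 (carbonylative macrocyclization). The alkenylpalladium may couple with the stannane before CO inserts, giving the nine-membered diene. The acylpalladium may also add across the C11=C13 methylene, or the chain may couple intermolecularly and oligomerise. The fallback sets out from 22 and comes back at 23, moving the ring closure to C1=C2. Protodestannylation of 22 (TsOH·H2O, CH2Cl2, 0 °C) gives the vinyl carbinol F1. An intermolecular carbonylative Stille coupling of its C4 iodide with tributyl(vinyl)stannane (Pd2(dba)3, AsPh3, CO, NMP) gives the divinyl ketone F2; this is an ordinary bimolecular ketone synthesis with C3 already in place. Ring-closing metathesis of F2 (second-generation Hoveyda–Grubbs catalyst, toluene, high dilution) between the C10 vinyl group and the vinyl ketone should then form the E C1=C2 bond and give 23.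

2. Step 13 (invertive esterification). The activated C8 alcohol is flanked by the ring carbon C7 and a neopentyl-type CH2, so displacement may be slow, and elimination toward C7 (a diene conjugated with the methylene lactone) may take over. The fallback sets out from 20 and comes back at 22. Dess–Martin oxidation gives the C8 ketone F3. Reagent-controlled Corey–Bakshi–Shibata reduction with (S)-2-methyl-CBS-oxazaborolidine and catecholborane (toluene, −78 °C; the branched C7 side is the large group) should give the 8R alcohol F4. Steglich esterification of F4 with 21 (DCC, DMAP, CH2Cl2) then gives 22 with retention.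

3. Step 12 (fragment union). The unprotected β-hydroxy aldehyde 18 may dehydrate or undergo retro-aldol cleavage in the aqueous ammonium chloride medium, and the allylzinc may be protonated before it adds. The fallback sets out from 18 and comes back at 20. N-(Trimethylsilyl)imidazole in CH2Cl2 masks the tertiary alcohol and gives the silylated aldehyde F5. An anhydrous Nozaki–Hiyama allylation of F5 with 10 (CrCl2, THF, rt), which proceeds through the same closed transition state, gives the silyl ether F6. Citric acid in methanol then removes the trimethylsilyl group only and gives 20.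

**Further compounds**

F1 | step 14 | vinyl carbinol, (1R,3R)-1-[(2S,3R)-2-[(Z)-3-(tert-butyldimethylsilyloxy)-2-iodoprop-1-en-1-yl]-4-methylene-5-oxotetrahydrofuran-3-yl]-3-hydroxy-3-methylpent-4-en-1-yl (R)-2-methylbutanoate | C=C1C(=O)O[C@H](/C=C(/CO[Si](C)(C)C(C)(C)C)I)[C@H]1[C@H](OC(=O)[C@H](C)CC)C[C@@](C)(O)C=C
F2 | step 14 | divinyl ketone, F1 with the C4 iodine replaced by a propenoyl group (C3 ketone, Z C4=C5) | C=C1C(=O)O[C@H](/C=C(/CO[Si](C)(C)C(C)(C)C)C(=O)C=C)[C@H]1[C@H](OC(=O)[C@H](C)CC)C[C@@](C)(O)C=C
F3 | step 13 | C8 ketone, (4S,5S)-5-[(Z)-3-(tert-butyldimethylsilyloxy)-2-iodoprop-1-en-1-yl]-4-[(R,E)-3-hydroxy-3-methyl-5-(tributylstannyl)pent-4-enoyl]-3-methylenedihydrofuran-2(3H)-one | C=C1C(=O)O[C@H](/C=C(/CO[Si](C)(C)C(C)(C)C)I)[C@H]1C(=O)C[C@@](C)(O)/C=C/[Sn](CCCC)(CCCC)CCCC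
F4 | step 13 | 8R alcohol, the C8 epimer of 20 (side chain 1R,3R) | C=C1C(=O)O[C@H](/C=C(/CO[Si](C)(C)C(C)(C)C)I)[C@H]1[C@H](O)C[C@@](C)(O)/C=C/[Sn](CCCC)(CCCC)CCCC
F5 | step 12 | silylated aldehyde, (R,E)-3-methyl-5-(tributylstannyl)-3-(trimethylsilyloxy)pent-4-enal | CCCC[Sn](CCCC)(CCCC)/C=C/[C@](C)(O[Si](C)(C)C)CC=O
F6 | step 12 | silyl ether, the C10 trimethylsilyl ether of 20 | C=C1C(=O)O[C@H](/C=C(/CO[Si](C)(C)C(C)(C)C)I)[C@H]1[C@@H](O)C[C@@](C)(O[Si](C)(C)C)/C=C/[Sn](CCCC)(CCCC)CCCC
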